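The route rests on closing ring C at the aryl ether bond O1–C8a, not at O1–C2. C8a lies ortho to the C4 carbonyl and meta to both O5 and O7 of ring A, so a fluoride placed there is activated for addition–elimination while the ring ethers do not deactivate it. The precursor is an open-chain (S)-β-hydroxy ketone with a 2-fluoroaryl ring A, its carbinol set by copper-catalysed asymmetric conjugate borylation/oxidation of a chalcone. Deprotonation then lets the C2 alkoxide displace fluoride: one operation forms ring C and leaves the C2–O bond untouched, so the (2S) centre is not exposed to the reversible oxa-Michael closure.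

Key step: step 8

Remark: open-chain intermediates are described with the flavanone numbering of the target (O1, C2, C3, C4, C4a, C5–C8, C8a; ring A = benzo ring, ring B = 2-aryl ring, ring C = pyranone ring). MOM = methoxymethyl, prenyl = 3-methylbut-2-en-1-yl.

Assumption: the facial sense of the Josiphos–CuCl borylation in step 7 is taken to follow simple (E)-chalcones. The ligand is written as the (R,SP) enantiomer; its mirror image is used if the first run gives the (R)-carbinol.

Step 1
Reactants: 1 5-fluorobenzene-1,3-diol (5-fluororesorcinol)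
Product: 2 1-fluoro-3,5-bis(methoxymethoxy)benzene
Conditions: MOMCl, i-Pr2NEt, CH2Cl2, 0 °C → rt
Reagents that add atoms: chloromethyl methyl ether, COCCl
Why: Double O-alkylation of the phenols (Williamson-type acetal ether formation) should give base-stable MOM ethers that also direct the two later lithiations.

Step 2
Reactants: 2 1-fluoro-3,5-bis(methoxymethoxy)benzene
Product: 4 5-fluoro-1,3-bis(methoxymethoxy)-2-(3-methylbut-2-en-1-yl)benzene, via aryllithium 3 (not isolated)
Conditions: n-BuLi, Et2O, −20 → 0 °C; CuBr·SMe2 (10 mol%), prenyl bromide, 0 °C → rt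
Reagents that add atoms: 1-bromo-3-methylbut-2-ene (prenyl bromide), CC(C)=CCBr
Why: Directed ortho-metalation under coordination control is expected at the C–H flanked by the two MOM ethers (cooperative chelation of n-BuLi in ether), and copper-assisted SN2 allylation at the primary carbon of prenyl bromide should give the linear prenyl arene.

Step 3
Reactants: 5 3-bromo-4-hydroxybenzaldehyde
Product: 6 3-bromo-4-(methoxymethoxy)benzaldehyde
Conditions: MOMCl, i-Pr2NEt, CH2Cl2, 0 °C → rt
Reagents that add atoms: chloromethyl methyl ether, COCCl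
Why: O-Alkylation of the acidic para-formyl phenol (Williamson-type) protects it as the same acid-labile acetal used on ring A.

Step 4
Reactants: 6 3-bromo-4-(methoxymethoxy)benzaldehyde
Product: 7 4-(methoxymethoxy)-3-(3-methylbut-2-en-1-yl)benzaldehyde
Conditions: Pd(PPh3)4 (5 mol%), tributyl(prenyl)stannane, DMF, 90 °C
Reagents that add atoms: tributyl(3-methylbut-2-en-1-yl)stannane, CCCC[Sn](CCCC)(CCCC)CC=C(C)C
Why: Stille coupling (oxidative addition of zerovalent palladium into C–Br, allyl transfer from tin, reductive elimination at the less substituted allyl terminus) should install the linear prenyl group and tolerate the aldehyde.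

Step 5
Reactants: 7 4-(methoxymethoxy)-3-(3-methylbut-2-en-1-yl)benzaldehyde
Product: 8 (2E)-N-methoxy-N-methyl-3-[4-(methoxymethoxy)-3-(3-methylbut-2-en-1-yl)phenyl]prop-2-enamide
Conditions: (EtO)2P(O)CH2C(O)N(OMe)Me, NaH, THF, 0 °C → rt
Reagents that add atoms: diethyl [2-[methoxy(methyl)amino]-2-oxoethyl]phosphonate, CCOP(=O)(CC(=O)N(C)OC)OCC
Why: Horner–Wadsworth–Emmons olefination with the stabilised amide phosphonate should give the (E)-enamide, which carries C2, C3 and C4 of the target.

Step 6
Reactants: 4 5-fluoro-1,3-bis(methoxymethoxy)-2-(3-methylbut-2-en-1-yl)benzene; 8 (2E)-N-methoxy-N-methyl-3-[4-(methoxymethoxy)-3-(3-methylbut-2-en-1-yl)phenyl]prop-2-enamide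
Product: 11 (2E)-1-[6-fluoro-2,4-bis(methoxymethoxy)-3-(3-methylbut-2-en-1-yl)phenyl]-3-[4-(methoxymethoxy)-3-(3-methylbut-2-en-1-yl)phenyl]prop-2-en-1-one, via aryllithium 9 (not isolated), via tetrahedral lithium adduct 10 (not isolated)
Conditions: 4, n-BuLi, THF, −78 °C; then 8, −78 °C; AcOH, −78 °C
Reagents that add atoms: none
Why: Directed ortho-metalation at the only remaining kind of ring C–H (flanked by F and OMOM, two equivalent sites) gives an ortho-fluoroaryllithium that is stable at −78 °C and adds 1,2 to the amide (Weinreb ketone synthesis); the chelated adduct prevents over-addition and releases the (E)-enone on cold acidic quench.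

Step 7
Reactants: 11 (2E)-1-[6-fluoro-2,4-bis(methoxymethoxy)-3-(3-methylbut-2-en-1-yl)phenyl]-3-[4-(methoxymethoxy)-3-(3-methylbut-2-en-1-yl)phenyl]prop-2-en-1-one
Product: 13 (3S)-1-[6-fluoro-2,4-bis(methoxymethoxy)-3-(3-methylbut-2-en-1-yl)phenyl]-3-hydroxy-3-[4-(methoxymethoxy)-3-(3-methylbut-2-en-1-yl)phenyl]propan-1-one, via β-boryl ketone 12 (not isolated)
Conditions: CuCl (5 mol%), NaOt-Bu (10 mol%), (R,SP)-Josiphos [(R)-1-[(SP)-2-(diphenylphosphino)ferrocenyl]ethyldicyclohexylphosphine] (6 mol%), B2pin2, MeOH, THF, rt; then NaBO3·4H2O, THF/H2O, 0 °C → rt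
Reagents that add atoms: sodium perborate tetrahydrate (NaBO3·4H2O), [Na+].[Na+].O[B-]1(O)OO[B-](O)(O)OO1
Why: Copper-catalysed enantioselective conjugate borylation should deliver boron to one face of C2 under control of the Josiphos ligand, and perborate oxidation of the C–B bond with retention then gives the (S)-carbinol; the unactivated prenyl alkenes are inert to the copper boryl.

Step 8
Reactants: 13 (3S)-1-[6-fluoro-2,4-bis(methoxymethoxy)-3-(3-methylbut-2-en-1-yl)phenyl]-3-hydroxy-3-[4-(methoxymethoxy)-3-(3-methylbut-2-en-1-yl)phenyl]propan-1-one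
Product: 16 (2S)-5,7-bis(methoxymethoxy)-2-[4-(methoxymethoxy)-3-(3-methylbut-2-en-1-yl)phenyl]-6-(3-methylbut-2-en-1-yl)-2,3-dihydro-4H-chromen-4-one, via potassium alkoxide 14 (not isolated), via Meisenheimer adduct 15 (not isolated)
Conditions: KHMDS (1.05 equiv), THF, −78 → −40 °C; pH 7 buffer
Reagents that add atoms: none
Why: KHMDS removes the O–H proton to give alkoxide 14, whose oxygen adds to C8a (ipso to fluorine) to form the σ-adduct 15 with the charge held as the C4 dienolate, and loss of fluoride as KF rearomatises ring A. The closest known reaction type is the intramolecular nucleophilic aromatic substitution (SNAr) of ortho-fluoroaryl ketones by alkoxides, as used for chromanones and xanthones. Ring C closes as a six-membered addition–elimination, formally a 6-exo-trig attack on the C8a=C8 bond with fluoride as the exocyclic leaving group. No new stereocentre remains in the product (C8a is sp3 only in 15), and C2 is carried over unchanged because only the O–H bond, never the C2–O bond, is broken. The step needs cyclisation to outrun retro-aldol cleavage and E1cB dehydration of the aldolate and to spare the product from base-induced ring opening; this is sought with one equivalent of base at low temperature (the entropically favoured fragmentation is slowed more than the intramolecular addition), the ortho C4 carbonyl with both ring-A ethers meta to C8a, and removal of the base as insoluble KF.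

Step 9
Reactants: 16 (2S)-5,7-bis(methoxymethoxy)-2-[4-(methoxymethoxy)-3-(3-methylbut-2-en-1-yl)phenyl]-6-(3-methylbut-2-en-1-yl)-2,3-dihydro-4H-chromen-4-one
Product: 17 (2S)-5,7-dihydroxy-2-[4-hydroxy-3-(3-methylbut-2-en-1-yl)phenyl]-6-(3-methylbut-2-en-1-yl)-2,3-dihydro-4H-chromen-4-one
Conditions: 3 M aq. HCl, MeOH, 40 °C
Reagents that add atoms: none
Why: Acid-catalysed solvolysis of the three MOM acetals (transacetalisation to dimethoxymethane) should free the phenols under conditions mild enough to avoid cyclisation of the prenyl groups onto the ortho-phenols, and without base, so C2 is not epimerised through ring opening.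

Compound list
1 | 5-fluorobenzene-1,3-diol | Oc1cc(O)cc(F)c1 | starting material
2 | 1-fluoro-3,5-bis(methoxymethoxy)benzene | COCOc1cc(F)cc(OCOC)c1 | intermediate
3 | [4-fluoro-2,6-bis(methoxymethoxy)phenyl]lithium | [Li]c1c(OCOC)cc(F)cc1OCOC | intermediate (not isolated)
4 | 5-fluoro-1,3-bis(methoxymethoxy)-2-(3-methylbut-2-en-1-yl)benzene | COCOc1cc(F)cc(OCOC)c1CC=C(C)C | intermediate
5 | 3-bromo-4-hydroxybenzaldehyde | O=Cc1ccc(O)c(Br)c1 | starting material
6 | 3-bromo-4-(methoxymethoxy)benzaldehyde | COCOc1ccc(C=O)cc1Br | intermediate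
7 | 4-(methoxymethoxy)-3-(3-methylbut-2-en-1-yl)benzaldehyde | COCOc1ccc(C=O)cc1CC=C(C)C | intermediate
8 | (2E)-N-methoxy-N-methyl-3-[4-(methoxymethoxy)-3-(3-methylbut-2-en-1-yl)phenyl]prop-2-enamide | CON(C)C(=O)/C=C/c1ccc(OCOC)c(CC=C(C)C)c1 | intermediate
9 | [6-fluoro-2,4-bis(methoxymethoxy)-3-(3-methylbut-2-en-1-yl)phenyl]lithium | [Li]c1c(F)cc(OCOC)c(CC=C(C)C)c1OCOC | intermediate (not isolated)
10 | lithium (2E)-1-[6-fluoro-2,4-bis(methoxymethoxy)-3-prenylphenyl]-1-[methoxy(methyl)amino]-3-[4-(methoxymethoxy)-3-prenylphenyl]prop-2-en-1-olate | [Li]OC(/C=C/c1ccc(OCOC)c(CC=C(C)C)c1)(N(C)OC)c1c(F)cc(OCOC)c(CC=C(C)C)c1OCOC | intermediate (not isolated)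
11 | (2E)-1-[6-fluoro-2,4-bis(methoxymethoxy)-3-(3-methylbut-2-en-1-yl)phenyl]-3-[4-(methoxymethoxy)-3-(3-methylbut-2-en-1-yl)phenyl]prop-2-en-1-one | COCOc1ccc(/C=C/C(=O)c2c(F)cc(OCOC)c(CC=C(C)C)c2OCOC)cc1CC=C(C)C | intermediate
12 | (3S)-1-[6-fluoro-2,4-bis(methoxymethoxy)-3-prenylphenyl]-3-[4-(methoxymethoxy)-3-prenylphenyl]-3-(4,4,5,5-tetramethyl-1,3,2-dioxaborolan-2-yl)propan-1-one | CC(C)=CCc1cc([C@@H](B2OC(C)(C)C(C)(C)O2)CC(=O)c3c(F)cc(OCOC)c(CC=C(C)C)c3OCOC)ccc1OCOC | intermediate (not isolated)
13 | (3S)-1-[6-fluoro-2,4-bis(methoxymethoxy)-3-(3-methylbut-2-en-1-yl)phenyl]-3-hydroxy-3-[4-(methoxymethoxy)-3-(3-methylbut-2-en-1-yl)phenyl]propan-1-one | CC(C)=CCc1cc([C@@H](O)CC(=O)c2c(F)cc(OCOC)c(CC=C(C)C)c2OCOC)ccc1OCOC | intermediate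
14 | potassium alkoxide of 13 (O1 deprotonated) | CC(C)=CCc1cc([C@@H]([O-])CC(=O)c2c(F)cc(OCOC)c(CC=C(C)C)c2OCOC)ccc1OCOC.[K+] | intermediate (not isolated)
15 | Meisenheimer σ-adduct: potassium (2S)-8a-fluoro-5,7-bis(methoxymethoxy)-2-[4-(methoxymethoxy)-3-prenylphenyl]-6-prenyl-3,8a-dihydro-2H-chromen-4-olate | CC(C)=CCc1cc([C@@H]2CC([O-])=C3C(OCOC)=C(CC=C(C)C)C(OCOC)=CC3(F)O2)ccc1OCOC.[K+] | intermediate (not isolated)
16 | (2S)-5,7-bis(methoxymethoxy)-2-[4-(methoxymethoxy)-3-(3-methylbut-2-en-1-yl)phenyl]-6-(3-methylbut-2-en-1-yl)-2,3-dihydro-4H-chromen-4-one | CC(C)=CCc1cc([C@@H]2CC(=O)c3c(cc(OCOC)c(CC=C(C)C)c3OCOC)O2)ccc1OCOC | intermediate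
17 | (2S)-5,7-dihydroxy-2-[4-hydroxy-3-(3-methylbut-2-en-1-yl)phenyl]-6-(3-methylbut-2-en-1-yl)-2,3-dihydro-4H-chromen-4-one | CC(C)=CCc1cc([C@@H]2CC(=O)c3c(cc(O)c(CC=C(C)C)c3O)O2)ccc1O | target

Total step count: 9. Longest linear sequence: 7 steps (5 → 6 → 7 → 8 → 11 → 13 → 16 → 17, steps 3 to 9).

Steps most likely to fail

Step 8. The alkoxide may fragment by retro-aldol cleavage and recombine, which would erode the enantiomeric purity, or the aldolate may dehydrate to the chalcone before fluoride is displaced. The product could also be opened again by residual base. The fallback sets out from 13 and returns at 16, and removes the carbonyl group before the ring is closed. NaBH4 in MeOH at 0 °C should reduce 13 to (3S)-1-[6-fluoro-2,4-bis(methoxymethoxy)-3-prenylphenyl]-3-[4-(methoxymethoxy)-3-prenylphenyl]propane-1,3-diol F1, as both epimers at the new carbinol, which does not matter. KOt-Bu in DMSO at 70 °C should then close the same O1–C8a bond by intramolecular SNAr on the now non-activated fluoroarene, where neither retro-aldol nor E1cB is possible, to give (2S)-5,7-bis(methoxymethoxy)-2-[4-(methoxymethoxy)-3-prenylphenyl]-6-prenylchroman-4-ol F2. Dess–Martin periodinane with NaHCO3 in CH2Cl2 oxidises the benzylic alcohol to 16.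

Step 2. Lithiation may partition between the site flanked by the two MOM ethers and the sites flanked by fluorine and one MOM ether, giving the wrong prenyl regioisomer or aryne-derived material. The fallback sets out from 1 and returns at 11, and fixes the substitution pattern by electrophilic chemistry. Nencki-type C-acetylation of 1 (AcOH, BF3·OEt2, 90 °C) should give 1-(2-fluoro-4,6-dihydroxyphenyl)ethan-1-one F3. C-Prenylation with prenyl bromide and DBU in THF should place the prenyl group between the two hydroxyls, giving 1-[6-fluoro-2,4-dihydroxy-3-(3-methylbut-2-en-1-yl)phenyl]ethan-1-one F4. MOMCl and NaH in DMF give 1-[6-fluoro-2,4-bis(methoxymethoxy)-3-(3-methylbut-2-en-1-yl)phenyl]ethan-1-one F5. Claisen–Schmidt condensation of F5 with aldehyde 7 (KOH, EtOH, rt) leads to chalcone 11.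

Step 7. Facial selectivity may be poor on the twisted, di-ortho-substituted aryl enone, or the peroxide oxidant may attack the activated C–F bond during the oxidation. The fallback sets out from 11 and returns at 13. Juliá–Colonna epoxidation (poly-D-leucine, urea–H2O2, DBU, THF) is a nucleophilic epoxidation that leaves the prenyl alkenes alone and should give (2S,3R)-[6-fluoro-2,4-bis(methoxymethoxy)-3-prenylphenyl][3-[4-(methoxymethoxy)-3-prenylphenyl]oxiran-2-yl]methanone F6. Reductive cleavage of the Cα–O bond with SmI2 (THF/MeOH, −90 °C) keeps the configuration at the aryl-bearing carbon and gives 13.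

Further compounds
F1 | step 8 | (3S)-1-[6-fluoro-2,4-bis(methoxymethoxy)-3-(3-methylbut-2-en-1-yl)phenyl]-3-[4-(methoxymethoxy)-3-(3-methylbut-2-en-1-yl)phenyl]propane-1,3-diol (both C1 epimers) | CC(C)=CCc1cc([C@@H](O)CC(O)c2c(F)cc(OCOC)c(CC=C(C)C)c2OCOC)ccc1OCOC
F2 | step 8 | (2S)-5,7-bis(methoxymethoxy)-2-[4-(methoxymethoxy)-3-(3-methylbut-2-en-1-yl)phenyl]-6-(3-methylbut-2-en-1-yl)chroman-4-ol (both C4 epimers) | CC(C)=CCc1cc([C@@H]2CC(O)c3c(cc(OCOC)c(CC=C(C)C)c3OCOC)O2)ccc1OCOC
F3 | step 2 | 1-(2-fluoro-4,6-dihydroxyphenyl)ethan-1-one | CC(=O)c1c(O)cc(O)cc1F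
F4 | step 2 | 1-[6-fluoro-2,4-dihydroxy-3-(3-methylbut-2-en-1-yl)phenyl]ethan-1-one | CC(=O)c1c(F)cc(O)c(CC=C(C)C)c1O
F5 | step 2 | 1-[6-fluoro-2,4-bis(methoxymethoxy)-3-(3-methylbut-2-en-1-yl)phenyl]ethan-1-one | CC(=O)c1c(F)cc(OCOC)c(CC=C(C)C)c1OCOC
F6 | step 7 | (2S,3R)-[6-fluoro-2,4-bis(methoxymethoxy)-3-(3-methylbut-2-en-1-yl)phenyl][3-[4-(methoxymethoxy)-3-(3-methylbut-2-en-1-yl)phenyl]oxiran-2-yl]methanone | O=C(c1c(F)cc(OCOC)c(CC=C(C)C)c1OCOC)[C@H]2O[C@@H]2c3ccc(OCOC)c(CC=C(C)C)c3
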